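**Plan**
1. Retrosynthesis cuts the Z-enol acetate first (C1=C2, from a C10 ethynyl group and acetic acid), then the lactone. The O–C12(=O) unit of the trans-fused α-methylene-γ-butyrolactone (ring B: O, C12, C11, C7, C6) is one molecule of CO2 held between the vinylic carbon C11 and the ring carbon C6, which are 1,3-related through C7.
2. C11 therefore becomes a vinyl nucleophile (enol triflate of a C7 acetyl group) and C6 an electrophile (axial 6α-mesylate, cis to the C7 chain) on the cyclohexane (ring A). Reductive carboxylation then closes O–C6 with inversion: a formal (3+2) annulation with CO2.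
3. Ring A comes from an arene: 5-hydroxy-2-methoxyacetophenone is ketalised and dearomatised to a quinone monoketal that already holds C6 (ketal), C9 (ketone) and the C7 side chain.
4. Forward order: C5 (Rh/BINAP isopropenylation), C10 (methylation, ethynylation), C7 and C8 (CuH reduction, enolate hydroxylation), C9 and C6 (hydride reductions), esters, enol triflate, CO2 annulation (ring B), enol acetate.
5. Stereochemistry: C5 from the chiral ligand; C10, C7, C8, C9 and C6 by substrate control in the chair that keeps the 10-methyl group axial; C6 is inverted in the lactone closure.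

Key step: step 17

Remark (assumption): 5-hydroxy-2-methoxyacetophenone (1) is taken as a catalogue phenol.
Remark (names): from 4 onward the ring carbons keep the elemane locants of the target (C5 isopropenyl, C6 lactone oxygen, C7 acrylate carbon C11, C8 angelate, C9 acetate, C10 methyl and the chain C1–C2). α is the ring face of the 10-methyl group, β the face of the C10 two-carbon chain; the target is 5α-isopropenyl, 6β-O, 7α-C11, 8β-OAng, 9α-OAc.

**Step 1**
Reactants: 1 5-hydroxy-2-methoxyacetophenone
Product: 2 4-methoxy-3-(2-methyl-1,3-dioxolan-2-yl)phenol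
Conditions: ethylene glycol, p-TsOH·H2O (cat.), toluene, reflux, Dean–Stark
Reagents that add atoms: ethylene glycol, OCCO
Why: Acid-catalysed ketalisation with azeotropic removal of water turns the aryl ketone into a dioxolane, so that the later dienone carries an sp3, non-conjugating C7 substituent and only one enone can react with rhodium; no stereocentre is formed.

**Step 2**
Reactants: 2 dioxolane-protected phenol
Product: 3 quinone monoketal
Conditions: PhI(OAc)2 (1.1 equiv), MeOH, 0 °C
Reagents that add atoms: methanol, CO
Why: Oxidative dearomatisation of a para-methoxyphenol with trivalent iodine in methanol (quinone monoketal formation) traps the aryloxenium ion at the methoxy-bearing carbon, giving the C6 ketal and the C9 ketone at once without a stereocentre.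

**Step 3**
Reactants: 3 quinone monoketal
Product: 4 (5R)-5-isopropenyl enone
Conditions: [Rh(cod)2]BF4 (3 mol%), (R)-BINAP (3.3 mol%), potassium isopropenyltrifluoroborate (3 equiv), Et3N, toluene/H2O, 40 °C
Reagents that add atoms: potassium isopropenyltrifluoroborate, C=C(C)[B-](F)(F)F.[K+]
Why: Hayashi–Miyaura rhodium-catalysed asymmetric conjugate addition of an alkenyltrifluoroborate goes to the unsubstituted enone (the other β-carbon is fully substituted), and the ligand selects the enone face so that C5 forms as the (R) centre, (R)-BINAP being the antipode that the 2-cyclohexenone model assigns to this face.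

**Step 4**
Reactants: 4 (5R)-5-isopropenyl enone
Product: 5 10-methyl enone
Conditions: LiN(i-Pr)2 (1.1 equiv), THF, −78 °C; MeI (1.5 equiv)
Reagents that add atoms: iodomethane, CI
Why: Kinetic deprotonation can only occur at C10 (cross-conjugated α'-enolate, no γ-hydrogen), and the enolate alkylation is expected trans to the neighbouring isopropenyl group, although this centre is planarised again in step 5.

**Step 5**
Reactants: 5 10-methyl enone
Product: 6 10β-ethynyl-10α-methyl enone
Conditions: KN(SiMe3)2 (1.2 equiv), THF, −78 °C; TMS-EBX (1.3 equiv), Bu4NF (1.3 equiv), −78 to −40 °C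
Reagents that add atoms: 1-[(trimethylsilyl)ethynyl]-1,2-benziodoxol-3(1H)-one (TMS-EBX), C[Si](C)(C)C#CI1OC(=O)c2ccccc12
Why: Electrophilic alkynylation of the tetrasubstituted potassium enolate with ethynylbenziodoxolone, formed in the flask from the silyl reagent and fluoride, should create the quaternary C10 centre, the reagent approaching anti to the adjacent 5α-isopropenyl group so that ethynyl is β and methyl α.

**Step 6**
Reactants: 6 10β-ethynyl-10α-methyl enone
Product: 7 silyl alkyne enone
Conditions: LiN(i-Pr)2 (1.1 equiv), Me3SiCl (1.5 equiv), THF, −78 °C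
Reagents that add atoms: chlorotrimethylsilane, C[Si](C)(C)Cl
Why: Deprotonation of the only acidic C–H and C-silylation of the acetylide protects the alkyne from copper acetylide formation in step 7, from the enolate base in step 8 and from low-valent cobalt in step 17; no stereocentre changes.

**Step 7**
Reactants: 7 silyl alkyne enone
Product: 8 saturated C9 ketone (H-7β)
Conditions: Cu(OAc)2 (5 mol%), 1,2-bis(diphenylphosphino)benzene (5 mol%), (EtO)2MeSiH (2 equiv), t-BuOH (2 equiv), toluene, 25 °C
Reagents that add atoms: none
Why: Copper hydride conjugate reduction (Stryker-type, catalytic in copper with a silane) should deliver hydride axially to the β-face of C7, anti to the 5α-isopropenyl group, so that the dioxolanyl chain becomes α-equatorial while tert-butanol protonates the copper enolate; C7 stays correctable by enolisation once C6 is a ketone.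

**Step 8**
Reactants: 8 saturated C9 ketone
Product: 9 8β-hydroxy ketone
Conditions: KN(SiMe3)2 (1.2 equiv), THF, −78 °C; trans-2-(phenylsulfonyl)-3-phenyloxaziridine (1.5 equiv)
Reagents that add atoms: 2-(phenylsulfonyl)-3-phenyloxaziridine, O=S(=O)(c1ccccc1)N1OC1c1ccccc1
Why: Davis oxidation of the potassium enolate, which can only form toward C8 because C10 is quaternary, should place the hydroxyl group on the β-face (equatorial, trans to the C7 chain), since the α-face of C8 is screened by the syn-axial 10α-methyl group and the axial C6 methoxy group.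

**Step 9**
Reactants: 9 8β-hydroxy ketone
Product: 10 8β-angelate ketone
Conditions: angelic acid (3 equiv), 2,4,6-Cl3C6H2COCl (3 equiv), Et3N (3.5 equiv), toluene, 25 °C; then 9, 80 °C
Reagents that add atoms: angelic acid, C/C=C(/C)C(O)=O
Why: Esterification through the mixed 2,4,6-trichlorobenzoic anhydride (Yamaguchi-type, without nucleophilic catalyst) acylates the secondary alcohol and is the standard way to keep the (Z)-geometry of the angelate; no stereocentre is touched.

**Step 10**
Reactants: 10 8β-angelate ketone
Product: 11 9α-alcohol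
Conditions: NaBH4 (1.5 equiv), CeCl3·7H2O (1.2 equiv), MeOH/THF, −78 to −40 °C
Reagents that add atoms: none
Why: Luche reduction should deliver hydride axially from the β-face of C9, because approach from the α-side is hindered by the adjacent axial 10α-methyl group, giving the equatorial 9α-alcohol trans to the 8β-ester, and the cold cerium-buffered medium limits acyl migration and desilylation.

**Step 11**
Reactants: 11 9α-alcohol
Product: 12 9α-acetate
Conditions: Ac2O (5 equiv), pyridine, DMAP (20 mol%), CH2Cl2, 25 °C
Reagents that add atoms: acetic anhydride, CC(=O)OC(C)=O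
Why: DMAP-catalysed acetylation of the neopentyl-type secondary alcohol installs the final C9 acetate; no stereocentre is touched.

**Step 12**
Reactants: 12 9α-acetate
Product: 13 C6 ketone
Conditions: oxalic acid (5% aq.), SiO2, CH2Cl2, 25 °C
Reagents that add atoms: water, O
Why: Acid hydrolysis of the acyclic dimethyl ketal, which should ionise much faster than the dioxolane (relief of strain between two substituted carbons), unmasks the C6 ketone while the side-chain ketone stays protected, so no β-diketone forms; C5 and C7 are α to the new ketone and already equatorial.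

**Step 13**
Reactants: 13 C6 ketone
Product: 14 6α-alcohol
Conditions: LiBH(s-Bu)3 (1.2 equiv), THF, −78 °C; aqueous NH4Cl
Reagents that add atoms: none
Why: Reduction with the bulky trialkylborohydride (L-selectride) must come from the β-face, because the axial α-trajectory is blocked by the syn-axial 10α-methyl group, which gives the axial 6α-alcohol cis to the C7 chain; the ketone should react much faster than the two esters at −78 °C.

**Step 14**
Reactants: 14 6α-alcohol
Product: 15 6α-mesylate
Conditions: MsCl (3 equiv), Et3N (5 equiv), CH2Cl2, 0 °C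
Reagents that add atoms: methanesulfonyl chloride, CS(=O)(=O)Cl
Why: Sulfonylation of the hindered axial alcohol (mesyl chloride with triethylamine, through sulfene) makes C6 an electrophile with retention of configuration while the side-chain ketone is still masked, which avoids E1cB loss of the mesylate.

**Step 15**
Reactants: 15 6α-mesylate
Product: 16 7α-acetyl mesylate
Conditions: p-TsOH·H2O (20 mol%), acetone/H2O 10:1, 40 °C
Reagents that add atoms: water, O
Why: Acid-catalysed transketalisation to acetone frees the methyl ketone under non-basic conditions, so that the β-mesylate and the β-angelate should not be eliminated; no stereocentre changes.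

**Step 16**
Reactants: 16 7α-acetyl mesylate
Product: 17 enol triflate
Conditions: Tf2O (1.5 equiv), 2,6-di-tert-butyl-4-methylpyridine (2 equiv), CH2Cl2, 0 to 25 °C
Reagents that add atoms: trifluoromethanesulfonic anhydride, O=S(=O)(OS(=O)(=O)C(F)(F)F)C(F)(F)F
Why: Enol triflate formation with triflic anhydride and a hindered pyridine (Stang conditions) should remove the proton from the accessible methyl group of the O-triflylated ketone, giving the 1,1-disubstituted alkenyl triflate without a strong base that would attack the esters or eliminate the mesylate.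

**Step 17**
Reactants: 17 enol triflate
Product: 19 silyl alkyne lactone, via manganese acrylate 18 (not isolated)
Conditions: cobalt diiodide (10 mol%), 2,9-dimethyl-1,10-phenanthroline (10 mol%), Mn powder (3 equiv), CO2 (1 atm), DMA, 25 °C; then 50 °C in the same flask
Reagents that add atoms: carbon dioxide, O=C=O
Why: Proposed new method: manganese reduces the cobalt diiodide–phenanthroline complex to monovalent cobalt, which adds oxidatively to the C11–OTf bond of 17 (not to the secondary mesylate or the silyl alkyne); after a second reduction the alkenylcobalt inserts CO2 to give acrylate 18, whose carboxylate oxygen displaces the axial 6α-mesylate on warming. The closest known reaction type is the cobalt- or nickel-catalysed reductive carboxylation of alkenyl triflates with CO2 and manganese, joined here to the ordinary O-alkylation of a carboxylate by a sulfonate, so that the step is in effect a (3+2) annulation of CO2 onto the C11–C7–C6 unit. Ring B closes by a 5-exo-tet substitution. The only stereocentre touched is C6, which is inverted: the oxygen arrives on the β-face anti to the α-mesylate and gives the trans ring fusion, while C7 is untouched. The step needs substitution to outrun E2 loss of the mesylate (H-5β and H-7β are antiperiplanar to it); the intramolecular, weakly basic carboxylate, the open β-face trajectory and the relief of 1,3-diaxial strain between the mesylate and the 10α-methyl group should favour it. Iodide is present only at catalyst level, so the mesylate is not converted into an alkyl halide that cobalt could reduce.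

**Step 18**
Reactants: 19 silyl alkyne lactone
Product: 20 ethynyl lactone
Conditions: AgNO3 (20 mol%), acetone/H2O/CH2Cl2, 25 °C
Reagents that add atoms: none
Why: Silver-catalysed protiodesilylation of the trimethylsilyl alkyne in aqueous acetone is neutral and should leave the α-methylene lactone and the ester groups untouched.

**Step 19**
Reactants: 20 ethynyl lactone
Product: 21 CNP0582479.1
Conditions: Ru(η3-CH2C(CH3)CH2)2(Ph2P(CH2)4PPh2) (5 mol%), AcOH (2 equiv), toluene, 65 °C
Reagents that add atoms: acetic acid, CC(O)=O
Why: Ruthenium-catalysed anti-Markovnikov addition of a carboxylic acid to a terminal alkyne through a ruthenium vinylidene (Dixneuf-type hydro-acyloxylation) gives the (Z)-enol ester by trans addition and needs no base, so the α-methylene lactone and the angelate should survive.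

**Compound list**
1 | 1-(5-hydroxy-2-methoxyphenyl)ethan-1-one | CC(=O)c1cc(O)ccc1OC | starting material
2 | 4-methoxy-3-(2-methyl-1,3-dioxolan-2-yl)phenol | CC1(OCCO1)c1cc(O)ccc1OC | intermediate
3 | 4,4-dimethoxy-3-(2-methyl-1,3-dioxolan-2-yl)cyclohexa-2,5-dien-1-one | O=C1C=CC(OC)(OC)C(C2(C)OCCO2)=C1 | intermediate
4 | (5R)-4,4-dimethoxy-3-(2-methyl-1,3-dioxolan-2-yl)-5-(prop-1-en-2-yl)cyclohex-2-en-1-one (5α-isopropenyl; C9 ketone, C6 ketal) | COC2(OC)C(C3(C)OCCO3)=CC(=O)C[C@@H]2C(=C)C | intermediate
5 | 10β-methyl derivative of 4 (methyl trans to the 5α-isopropenyl group) | COC2(OC)C(C3(C)OCCO3)=CC(=O)[C@@H](C)[C@@H]2C(=C)C | intermediate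
6 | 10β-ethynyl-5α-isopropenyl-6,6-dimethoxy-10α-methyl-7-(2-methyl-1,3-dioxolan-2-yl)cyclohex-7-en-9-one | COC2(OC)C(C3(C)OCCO3)=CC(=O)[C@@](C)(C#C)[C@@H]2C(=C)C | intermediate
7 | 10β-[(trimethylsilyl)ethynyl] analogue of 6 | COC2(OC)C(C3(C)OCCO3)=CC(=O)[C@@](C)(C#C[Si](C)(C)C)[C@@H]2C(=C)C | intermediate
8 | 5α-isopropenyl-6,6-dimethoxy-10α-methyl-7α-(2-methyl-1,3-dioxolan-2-yl)-10β-[(trimethylsilyl)ethynyl]cyclohexan-9-one (H-7β) | COC2(OC)[C@H](C3(C)OCCO3)CC(=O)[C@@](C)(C#C[Si](C)(C)C)[C@@H]2C(=C)C | intermediate
9 | 8β-hydroxy derivative of 8 | COC2(OC)[C@H](C3(C)OCCO3)[C@@H](O)C(=O)[C@@](C)(C#C[Si](C)(C)C)[C@@H]2C(=C)C | intermediate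
10 | 8β-angelate ((Z)-2-methylbut-2-enoate) of 9 | COC2(OC)[C@H](C3(C)OCCO3)[C@@H](OC(=O)/C(C)=C\C)C(=O)[C@@](C)(C#C[Si](C)(C)C)[C@@H]2C(=C)C | intermediate
11 | 9α-alcohol (8β-angelate, 6,6-dimethoxy) | COC2(OC)[C@H](C3(C)OCCO3)[C@@H](OC(=O)/C(C)=C\C)[C@H](O)[C@@](C)(C#C[Si](C)(C)C)[C@@H]2C(=C)C | intermediate
12 | 9α-acetate 8β-angelate (6,6-dimethoxy) | COC2(OC)[C@H](C3(C)OCCO3)[C@@H](OC(=O)/C(C)=C\C)[C@H](OC(C)=O)[C@@](C)(C#C[Si](C)(C)C)[C@@H]2C(=C)C | intermediate
13 | C6 ketone (9α-acetate, 8β-angelate, 7α-dioxolanyl) | O=C2[C@H](C3(C)OCCO3)[C@@H](OC(=O)/C(C)=C\C)[C@H](OC(C)=O)[C@@](C)(C#C[Si](C)(C)C)[C@@H]2C(=C)C | intermediate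
14 | axial 6α-alcohol | O[C@@H]2[C@H](C3(C)OCCO3)[C@@H](OC(=O)/C(C)=C\C)[C@H](OC(C)=O)[C@@](C)(C#C[Si](C)(C)C)[C@@H]2C(=C)C | intermediate
15 | 6α-methanesulfonate | CS(=O)(=O)O[C@@H]2[C@H](C3(C)OCCO3)[C@@H](OC(=O)/C(C)=C\C)[C@H](OC(C)=O)[C@@](C)(C#C[Si](C)(C)C)[C@@H]2C(=C)C | intermediate
16 | 7α-acetyl 6α-methanesulfonate | CS(=O)(=O)O[C@@H]2[C@H](C(C)=O)[C@@H](OC(=O)/C(C)=C\C)[C@H](OC(C)=O)[C@@](C)(C#C[Si](C)(C)C)[C@@H]2C(=C)C | intermediate
17 | 7α-[1-(trifluoromethanesulfonyloxy)vinyl] 6α-methanesulfonate | CS(=O)(=O)O[C@@H]2[C@H](C(=C)OS(=O)(=O)C(F)(F)F)[C@@H](OC(=O)/C(C)=C\C)[C@H](OC(C)=O)[C@@](C)(C#C[Si](C)(C)C)[C@@H]2C(=C)C | intermediate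
18 | 2-substituted acrylate (C11 carboxylate, divalent manganese salt) with 6α-methanesulfonate, not isolated | CS(=O)(=O)O[C@@H]2[C@H](C(=C)C(=O)[O-])[C@@H](OC(=O)/C(C)=C\C)[C@H](OC(C)=O)[C@@](C)(C#C[Si](C)(C)C)[C@@H]2C(=C)C | intermediate
19 | trans-fused α-methylene lactone with 10β-[(trimethylsilyl)ethynyl] group | C=C1C(=O)O[C@H]2[C@H]1[C@@H](OC(=O)/C(C)=C\C)[C@H](OC(C)=O)[C@@](C)(C#C[Si](C)(C)C)[C@@H]2C(=C)C | intermediate
20 | trans-fused α-methylene lactone with 10β-ethynyl group | C=C1C(=O)O[C@H]2[C@H]1[C@@H](OC(=O)/C(C)=C\C)[C@H](OC(C)=O)[C@@](C)(C#C)[C@@H]2C(=C)C | intermediate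
21 | CNP0582479.1 | C=C1C(=O)O[C@H]2[C@H]1[C@@H](OC(=O)/C(C)=C\C)[C@H](OC(C)=O)[C@@](C)(/C=C\OC(C)=O)[C@@H]2C(=C)C | target

**Totals**
Total step count: 19. Longest linear sequence: 19 steps (fully linear from 1).

**Steps most likely to fail**

Step 17 (proposed new method). The closure may be outrun by E2 loss of the axial mesylate, the manganese carboxylate may be too poor a nucleophile for a trans-fused 5-exo-tet closure, or the alkenylcobalt may be protonated instead of carboxylated. The fallback sets out from 17. Palladium-catalysed carbonylation of the enol triflate (Pd(OAc)2, 1,1'-bis(diphenylphosphino)ferrocene, CO 1 atm, KOAc, DMF, 60 °C, aqueous work-up) is a known route from enol triflates to acrylic acids and should give the mesyloxy acrylic acid F1. F1 is isolated and closed separately as its caesium salt (Cs2CO3, DMF, 40 °C), which comes back to the route at 19.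

Step 7. Hydride transfer to a β-carbon flanked by two fully substituted carbons may not take place, or may occur from the wrong face. The fallback sets out from 7 and moves control of C7 to an enolisable position. Selective hydrolysis of the ring ketal (oxalic acid, SiO2) gives the ene-dione F2, and zinc in acetic acid reduces it to the 1,4-dione F3, in which C7 equilibrates to the equatorial epimer. Kinetic enolisation toward C8 and Davis oxidation give the 8β-hydroxy dione F4, and mixed-anhydride angeloylation gives the angelate F5. Luche reduction of both ketones, with the axial 10α-methyl group directing hydride to the β-face at C9 and at C6, gives the diol F6. Acetylation of the less hindered equatorial 9α-hydroxyl (Ac2O, pyridine, 0 °C) comes back to the route at 14.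

Step 16. The β-mesyloxy ketone may lose the mesylate by enolisation toward C7, or triflation may give the internal enol triflate. The fallback sets out from 14 and installs the leaving group last. Silylation (TBSOTf, 2,6-lutidine) gives the silyl ether F7, and dioxolane removal (p-TsOH, acetone/H2O) gives the methyl ketone F8, whose β-silyloxy group does not eliminate. Kinetic enolisation and O-triflation (NaN(SiMe3)2, N-(5-chloro-2-pyridyl)triflimide, THF, −78 °C) give the enol triflate F9, and HF·pyridine frees the alcohol F10. Mesylation (MsCl, Et3N) comes back to the route at 17.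

**Further compounds**
F1 | step 17 | 2-substituted acrylic acid with 6α-methanesulfonate (free acid of 18) | CS(=O)(=O)O[C@@H]2[C@H](C(=C)C(O)=O)[C@@H](OC(=O)/C(C)=C\C)[C@H](OC(C)=O)[C@@](C)(C#C[Si](C)(C)C)[C@@H]2C(=C)C
F2 | step 7 | ene-dione: 7-(2-methyl-1,3-dioxolan-2-yl)cyclohex-7-ene-6,9-dione with 5α-isopropenyl, 10α-methyl, 10β-(trimethylsilyl)ethynyl | O=C2C(C3(C)OCCO3)=CC(=O)[C@@](C)(C#C[Si](C)(C)C)[C@@H]2C(=C)C
F3 | step 7 | 6,9-dione with 7α-dioxolanyl chain (H-7β) | O=C2[C@H](C3(C)OCCO3)CC(=O)[C@@](C)(C#C[Si](C)(C)C)[C@@H]2C(=C)C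
F4 | step 7 | 8β-hydroxy 6,9-dione | O=C2[C@H](C3(C)OCCO3)[C@@H](O)C(=O)[C@@](C)(C#C[Si](C)(C)C)[C@@H]2C(=C)C
F5 | step 7 | 8β-angelate 6,9-dione | O=C2[C@H](C3(C)OCCO3)[C@@H](OC(=O)/C(C)=C\C)C(=O)[C@@](C)(C#C[Si](C)(C)C)[C@@H]2C(=C)C
F6 | step 7 | 6α,9α-diol 8β-angelate | O[C@@H]2[C@H](C3(C)OCCO3)[C@@H](OC(=O)/C(C)=C\C)[C@H](O)[C@@](C)(C#C[Si](C)(C)C)[C@@H]2C(=C)C
F7 | step 16 | 6α-tert-butyldimethylsilyl ether of 14 | CC(C)(C)[Si](C)(C)O[C@@H]2[C@H](C3(C)OCCO3)[C@@H](OC(=O)/C(C)=C\C)[C@H](OC(C)=O)[C@@](C)(C#C[Si](C)(C)C)[C@@H]2C(=C)C
F8 | step 16 | 7α-acetyl 6α-silyl ether | CC(C)(C)[Si](C)(C)O[C@@H]2[C@H](C(C)=O)[C@@H](OC(=O)/C(C)=C\C)[C@H](OC(C)=O)[C@@](C)(C#C[Si](C)(C)C)[C@@H]2C(=C)C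
F9 | step 16 | enol triflate 6α-silyl ether | CC(C)(C)[Si](C)(C)O[C@@H]2[C@H](C(=C)OS(=O)(=O)C(F)(F)F)[C@@H](OC(=O)/C(C)=C\C)[C@H](OC(C)=O)[C@@](C)(C#C[Si](C)(C)C)[C@@H]2C(=C)C
F10 | step 16 | enol triflate 6α-alcohol | O[C@@H]2[C@H](C(=C)OS(=O)(=O)C(F)(F)F)[C@@H](OC(=O)/C(C)=C\C)[C@H](OC(C)=O)[C@@](C)(C#C[Si](C)(C)C)[C@@H]2C(=C)C
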